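Slowness comes first: we ask whether the oak run slows by more than its falling X accounts for.

| flask | X | J | remark |
|---|---|---|---|
| maple | 0.020 M | 1.3 mM | the very flask that is asked about, followed so far |
| oak | 0.020 M | 0.87 mM | run made earlier |
| flask | 0.020 M | 1.3 mM |  |

| run | time / min | L / % |
|---|---|---|
| maple | 0.667 | 13.3 |
| maple | 1.33 | 24.4 |
| maple | 2.00 | 34.0 |
| maple | 2.50 | 39.7 |
| maple | 3.00 | 45.0 |
| oak | 0.500 | 7.3 |
| oak | 0.833 | 11.8 |
| oak | 1.50 | 19.9 |
| oak | 3.00 | 33.3 |
| oak | 6.00 | 49.5 |

(each reading ± 0.5 percentage points)

* apparent order in J when 30 % of the X are converted (percent change of the rate of making L for one percent more J charged)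

- what was read earlier has a scatter of 0.5 percentage points, one standard deviation

If the rate follows X times working J, the logarithm of the fraction of X left falls evenly while J stands. We count X not read as L as left. In the oak run that logarithm falls by 0.405 in the first 3.00 min, but by less in the equal stretch after it, 0.278. So we suppose J decays (catalyst deactivation) and take the logarithm of that ratio over the stretch as λ, the loss constant, the proportion of working J lost per minute: 0.125 min⁻¹.

A flask with one percent more J reaches a fixed conversion about one percent sooner, and so it spares about λt percent of its J, where t is the time to that conversion. In the maple run 30 % comes near 1.72 min, so we reckon the order as one plus λt, 1.22. The forecast differs: it gives 1.4, suspecting “probably through time-dependent catalyst loss or inhibition”. The flask gives 1.2.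

    X + J → Q (k = 3.32 L mol⁻¹ s⁻¹)
    Q ⇌ J + L (K = 0.470 M, k = 0.809 s⁻¹)
    J → Z (k = 0.00212 s⁻¹)

In a simulated run without the path from J to Z, the order is 1.0 instead of 1.2. We carry λ on in this flask, from 30 % conversion to 70.0 %, reached at 7.48 min. X falls to 0.429 of its level and working J shrinks with λ, so the rate should fall to 0.206 of its value; the flask gives 0.22.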